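Ring B (C5, C6, C7, C8, C9, C10) is not cyclised but grown from a cyclopentanone: C9 is inserted between the carbonyl carbon C8 and the quaternary C10 of a trans-hydrindanone (used as its dibromomethyl carbinol) that already holds ring A with its 3β-hydroxyl, C4 gem-dimethyl group and C10 methyl. A β-oxido carbenoid rearrangement shifts C10 onto the carbenoid carbon and gives, in the same flask, the C8=C9 lithium enolate, which formaldehyde attacks at C9 on the α face, opposite the axial C10 methyl; ring B, C11 and the C9 configuration arise together. Methyl addition to C8, Mitsunobu etherification with umbelliferone and acylation complete the route from (S)-Hajos–Parrish ketone.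

Key step: step 7

Remark on numbering: drimane numbering is used throughout (ring A: C1–C5 and C10; ring B: C5–C10; C11 on C9; C12 on C8; β is the face of the C10 methyl), and the five-membered precursor ring keeps the labels C5, C6, C7, C8 and C10.

Step 1
Reactants: 1 (S)-Hajos–Parrish ketone
Product: 2 (S)-Hajos–Parrish ketone 8-(ethylene ketal)
Conditions: HOCH2CH2OH, p-TsOH·H2O (cat.), 4 Å MS, CH2Cl2, rt
Reagents that add atoms: ethylene glycol, OCCO
Why: Acid-catalysed dioxolane formation is selective for the saturated cyclopentanone carbonyl C8 because the C3 carbonyl is deactivated by conjugation with the C4=C5 double bond; no stereocentre is formed.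

Step 2
Reactants: 2 (S)-Hajos–Parrish ketone 8-(ethylene ketal)
Product: 3 4,4-dimethyl-5(6)-en-3-one 8-(ethylene ketal)
Conditions: KOtBu (3 equiv), MeI (excess), t-BuOH/THF, 0 °C to rt
Reagents that add atoms: iodomethane, CI
Why: Deconjugative α,α-dialkylation through the extended potassium dienolate places both methyl groups on C4 and moves the double bond to C5=C6; no new stereocentre.

Step 3
Reactants: 3 4,4-dimethyl-5(6)-en-3-one 8-(ethylene ketal)
Product: 4 trans-fused 4,4,10-trimethylhydrindan-3-one 8-(ethylene ketal)
Conditions: H2 (5 bar), Pd/C, EtOAc, rt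
Reagents that add atoms: none
Why: Heterogeneous catalytic hydrogenation should add H2 to C5=C6 from the α face, because the β face is covered by the C10 methyl and the axial 4β-methyl, which sets 5α-H and the trans ring fusion.

Step 4
Reactants: 4 trans-fused 4,4,10-trimethylhydrindan-3-one 8-(ethylene ketal)
Product: 5 3β-hydroxy-4,4,10-trimethyl-trans-hydrindane 8-(ethylene ketal)
Conditions: NaBH4, MeOH, 0 °C
Reagents that add atoms: none
Why: Borohydride reduction with axial hydride delivery on the α face, away from the axial 4β-methyl, should give the equatorial 3β-alcohol as in 4,4-dimethyl-3-oxo terpenoids.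

Step 5
Reactants: 5 3β-hydroxy-4,4,10-trimethyl-trans-hydrindane 8-(ethylene ketal)
Product: 6 3β-hydroxy-4,4,10-trimethyl-trans-hydrindan-8-one
Conditions: 1 M aq. HCl, THF, rt
Reagents that add atoms: water, O
Why: Acid-catalysed ketal hydrolysis frees the C8 ketone, and the trans ring fusion cannot epimerise because C5 is not α to the carbonyl.

Step 6
Reactants: 6 3β-hydroxy-4,4,10-trimethyl-trans-hydrindan-8-one
Product: 7 8α-(dibromomethyl)-4,4,10-trimethyl-trans-hydrindane-3β,8β-diol
Conditions: CH2Br2, lithium 2,2,6,6-tetramethylpiperidide (LiTMP), THF, −78 °C; AcOH, −78 °C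
Reagents that add atoms: dibromomethane, BrCBr
Why: 1,2-Addition of dibromomethyllithium, generated in the presence of the ketone, should occur on the α face opposite the angular C10 methyl (this carbinol centre is lost in step 7), with the C3 hydroxyl carried as its lithium alkoxide.

Step 7
Reactants: 7 8α-(dibromomethyl)-4,4,10-trimethyl-trans-hydrindane-3β,8β-diol
Product: 10 3β,11-dihydroxy-12-nor-9βH-driman-8-one, via β-oxido carbenoid 8 (not isolated), via lithium enolate 9 (not isolated)
Conditions: n-BuLi (3.2 equiv), THF, −95 to −60 °C; then CH2O gas (cracked paraformaldehyde), −78 °C; AcOH, −78 °C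
Reagents that add atoms: formaldehyde, C=O
Why: Butyllithium deprotonates both hydroxyls and exchanges one bromine, and the β-oxido carbenoid 8 then expels LiBr while the C8–C10 bond shifts to the carbenoid carbon C9, giving lithium enolate 9 with its double bond fixed between C8 and C9. The closest known reaction type is the β-oxido carbenoid (dibromomethyllithium) ring enlargement of cycloalkanones with trapping of the regiospecific enolate, here by aldol addition to formaldehyde. Ring B is closed by ring enlargement, a 1,2-shift of a ring bond from C8 to the exocyclic carbon C9 (five to six ring atoms), not by a cyclisation. The only new stereocentre, C9, is set in the aldol event: formaldehyde attacks C9 of the half-chair enolate axially on the α face, anti to the adjacent pseudo-axial C10 methyl, which gives the 9α-hydroxymethyl, 9β-H ketone. The step needs migration of the quaternary C10 rather than C7, which the higher migratory aptitude of the more substituted, more electron-rich carbon towards the electrophilic carbenoid centre should secure, and it needs C-attack without later C9 epimerisation, which the small aldehyde electrophile and the cold acetic acid quench should secure.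

Step 8
Reactants: 10 3β,11-dihydroxy-12-nor-9βH-driman-8-one
Product: 11 9βH-drimane-3β,8β,11-triol
Conditions: MeLi, anhydrous CeCl3, THF, −78 to −40 °C; then H2O
Reagents that add atoms: methyllithium, C[Li]
Why: Organocerium 1,2-addition (low basicity, so no enolisation, retro-aldol or C9 epimerisation) should deliver methyl to C8 equatorially from the α face, because axial β attack is blocked by the 1,3-diaxial C10 methyl and the cerium alkoxide of the α-oriented C11 oxygen can guide the reagent to the same face, giving 8α-methyl and 8β-OH.

Step 9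
Reactants: 11 9βH-drimane-3β,8β,11-triol; 12 umbelliferone
Product: 13 11-O-(2-oxo-2H-chromen-7-yl)-9βH-drimane-3β,8β,11-triol
Conditions: PPh3, DIAD, THF, 0 °C to rt
Reagents that add atoms: none
Why: In this Mitsunobu etherification only the primary C11 hydroxyl should be activated (the neopentylic 3β-OH and the tertiary 8β-OH are too hindered) and displaced by the acidic phenol at a non-stereogenic carbon, while the trans-diaxial 8β-OH cannot close an oxetane.

Step 10
Reactants: 13 11-O-(2-oxo-2H-chromen-7-yl)-9βH-drimane-3β,8β,11-triol
Product: 14 target, 3β-isobutyrate of 13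
Conditions: (i-PrCO)2O, DMAP (cat.), pyridine, CH2Cl2, rt
Reagents that add atoms: isobutyric anhydride, CC(C)C(=O)OC(=O)C(C)C
Why: DMAP-catalysed acylation should esterify the equatorial secondary 3β-hydroxyl while the axial tertiary 8β-hydroxyl stays free, and no stereocentre is touched.

Compound list
1 | (S)-Hajos–Parrish ketone, (7aS)-7a-methyl-2,3,7,7a-tetrahydro-1H-indene-1,5(6H)-dione | O=C1CC[C@@]2(C)C(=C1)CCC2=O | starting material
2 | (S)-Hajos–Parrish ketone 8-(ethylene ketal): dioxolane on the cyclopentanone carbon C8, C4=C5 enone intact | O=C1CC[C@@]2(C)C(=C1)CCC23OCCO3 | intermediate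
3 | 4,4,10β-trimethyl-hydrind-5(6)-en-3-one 8-(ethylene ketal) | O=C1CC[C@@]2(C)C(=CCC23OCCO3)C1(C)C | intermediate
4 | trans-fused (5α-H, 10β-Me) 4,4,10-trimethylhydrindan-3-one 8-(ethylene ketal) | O=C1CC[C@@]2(C)[C@@H](CCC23OCCO3)C1(C)C | intermediate
5 | 3β-hydroxy-4,4,10-trimethyl-trans-hydrindane 8-(ethylene ketal) | O[C@H]1CC[C@@]2(C)[C@@H](CCC23OCCO3)C1(C)C | intermediate
6 | 3β-hydroxy-4,4,10-trimethyl-trans-hydrindan-8-one (5α-H, 10β-Me) | O[C@H]1CC[C@@]2(C)[C@@H](CCC2=O)C1(C)C | intermediate
7 | 8α-(dibromomethyl)-4,4,10-trimethyl-trans-hydrindane-3β,8β-diol | O[C@H]1CC[C@@]2(C)[C@@H](CC[C@@]2(O)C(Br)Br)C1(C)C | intermediate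
8 | β-oxido carbenoid: 3,8-dilithium alkoxide of 7 with Li and Br on the exocyclic carbon C9 | [Li]O[C@H]1CC[C@@]2(C)[C@@H](CC[C@@]2(O[Li])C([Li])Br)C1(C)C | intermediate
9 | ring-enlarged lithium enolate: dilithium 11,12-dinordrim-8(9)-ene-3β,8-diolate | [Li]O[C@H]1CC[C@@]2(C)[C@@H](CCC(O[Li])=C2)C1(C)C | intermediate
10 | 3β,11-dihydroxy-12-nor-9βH-driman-8-one (9α-CH2OH axial, 5α-H, 10β-Me) | O[C@H]1CC[C@@]2(C)[C@@H](CCC(=O)[C@H]2CO)C1(C)C | intermediate
11 | 9βH-drimane-3β,8β,11-triol (8α-Me, 9α-CH2OH) | O[C@H]1CC[C@@]2(C)[C@@H](CC[C@](C)(O)[C@H]2CO)C1(C)C | intermediate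
12 | umbelliferone, 7-hydroxy-2H-chromen-2-one | Oc1ccc2ccc(=O)oc2c1 | starting material
13 | 11-O-(2-oxo-2H-chromen-7-yl)-9βH-drimane-3β,8β,11-triol | O[C@H]1CC[C@@]2(C)[C@@H](CC[C@](C)(O)[C@H]2COc2ccc3ccc(=O)oc3c2)C1(C)C | intermediate
14 | (2S,4aS,5R,6S,8aR)-6-hydroxy-1,1,4a,6-tetramethyl-5-{[(2-oxo-2H-chromen-7-yl)oxy]methyl}decahydronaphthalen-2-yl 2-methylpropanoate | CC(C)C(=O)O[C@H]1CC[C@@]2(C)[C@@H](CC[C@](C)(O)[C@H]2COc2ccc3ccc(=O)oc3c2)C1(C)C | target

Total step count: 10. Longest linear sequence: 10 steps (1 to 14).

Steps most likely to fail: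

Step 7. The ring CH2 (C7) may migrate in place of C10, or the carbenoid may collapse by other paths, so that the enolate forms with the wrong connectivity or not at all. The fallback sets out from ketone 6 and changes the ring enlargement to a cationic one. Addition of (PhS)2CHLi (THF, −78 °C) would give the 8α-[bis(phenylthio)methyl] carbinol F1. CuOTf (as (CuOTf)2·C6H6) with i-Pr2NEt in benzene would ionise one C–S bond, and the sulfur-stabilised cation would take the more electron-rich C10 in a semipinacol shift to give the ring-enlarged 9-(phenylthio)-8-ketone F2. Reductive C–S cleavage with lithium naphthalenide (LiC10H8, THF, −78 °C) would regenerate lithium enolate 9, and formaldehyde would lead back to 10.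

Step 8. Methyl may attack on the β face because the axial 9α-CH2O group hinders the equatorial trajectory, or enolisation and retro-aldol may consume the ketone. The fallback sets out from 10 and uses thermodynamic control of the new C–C bond. Dimethylsulfoxonium methylide (Me3S(O)I, NaH, DMSO, rt) forms its betaine reversibly and should place the methylene equatorial, giving the 8β,12-epoxide F3. LiAlH4 (THF, 0 °C) would open it at the primary carbon C12 and return to triol 11.

Step 9. Displacement at the β-branched, axial C11 may be too slow, so that the activated alcohol is diverted to hydrazide alkylation. The fallback sets out from 11 and forms the aryl–oxygen bond instead of the alkyl–oxygen bond. Pd-catalysed C–O cross-coupling with commercial 7-bromocoumarin ([(C3H5)PdCl]2, RockPhos, Cs2CO3, toluene, 90 °C) should favour the primary alcohol and give 13 directly (no new compound, F0).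

Further compounds
F1 | step 7 | 8α-[bis(phenylthio)methyl]-4,4,10-trimethyl-trans-hydrindane-3β,8β-diol | O[C@H]1CC[C@@]2(C)[C@@H](CC[C@@]2(O)C(Sc2ccccc2)Sc2ccccc2)C1(C)C
F2 | step 7 | 3β-hydroxy-9-(phenylthio)-11,12-dinordriman-8-one (C9 epimers) | O[C@H]1CC[C@@]2(C)[C@@H](CCC(=O)C2Sc2ccccc2)C1(C)C
F3 | step 8 | 8β,12-epoxy-9βH-drimane-3β,11-diol | O[C@H]1CC[C@@]2(C)[C@@H](CC[C@]3(OC3)[C@H]2CO)C1(C)C
F0 | step 9 | none | none
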